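Slowness showed first: at 49.98 min the grey run still held 18 % of its charge as solid substrate, and the earliest products were small readings.

| setting | violet | grey | red | flask |
|---|---|---|---|---|
| solid substrate | 0.034 M | 0.075 M | 0.050 M | 0.050 M |
| coupling partner | 1.2 equiv | 1.2 equiv | 1.8 equiv | 1.20 equiv |
| remark | run made earlier | run made earlier | run made earlier |  |
| time |  |  |  | 4.0 h |

| run | time / h | isomer of the product / % | target / % | solid substrate / % |
|---|---|---|---|---|
| violet | 0.333 | 14 | 7 | 25 |
| violet | 0.500 | 23 | 11 | 3 |
| violet | 0.833 | 36 | 18 | 1 |
| violet | 1.33 | 41 | 21 | 0 |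
| violet | 2.50 | 48 | 24 | 0 |
| violet | 4.00 | 51 | 23 | 0 |
| grey | 0.333 | 11 | 9 | 57 |
| grey | 0.500 | 24 | 11 | 44 |
| grey | 0.833 | 31 | 17 | 18 |
| grey | 1.33 | 43 | 18 | 0 |
| grey | 2.50 | 49 | 24 | 0 |
| grey | 4.00 | 51 | 22 | 1 |
| red | 0.833 | 44 | 19 | 0 |
| red | 1.50 | 52 | 24 | 2 |
| red | 2.50 | 50 | 25 | 0 |
| red | 3.00 | 54 | 26 | 1 |
| red | 4.00 | 53 | 24 | 1 |

(standard deviation of a reading: 1.5 percentage points)

- what was read earlier has a scatter of 1.5 percentage points, one standard deviation
- at the start none of the solid substrate is in solution

- ratio of isomer of the product to target at 4.0 min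
- ratio of isomer of the product to target at 30 min
- ratio of isomer of the product to target at 4.0 h

I wrote Q for the isomer of the product and P for the target, and I reckoned ratios in common logarithms (L), where they become distances in decades.

1. I pooled the 4-hour readings of violet, grey and red. This gave 2.25, which I kept as the late ratio ρ, pooled Q over pooled P, so L = 0.352. The flask's 0.050 M lies between violet's 0.034 M and grey's 0.075 M, so I carried ρ over.

2. Violet and grey pooled gave 2.14 at 30 min, so L = 0.330.

3. The same runs gave 1.56 at 19.98 min, so L = 0.193.

4. A straight line in L through both, run back to 4.0 min, gave a ratio of 0.949.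

5. That slope was the weak link: it joined two ratios of small readings with a scatter of 1.5 percentage points. So I took the line as one edge and the flat 19.98 min ratio as the other, and their middle in L gave 1.22.

I committed to 1.22, 2.14 and 2.25. The forecast said 1.9, 2.1 and 2.15; of the earliest value it wrote, “I expect about 2 with a wide, low-skewed range”. Its early number stood higher than mine.

The flask gave 1.29, 2.08 and 2.19. We parted at 4.0 min, where the forecast stood 1.47 times the result.

    solid substrate ⇌ starting material, rate k1*(cs1 - [starting material]) while solid is left; crystals form when [starting material] > cs1 (solubility = 20.0 mM, k = 0.170 min⁻¹)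
    intermediate ⇌ target (K = 0.960, k = 1.70 min⁻¹)
    starting material + coupling partner → intermediate + by-product (k = 1.20 L mol⁻¹ min⁻¹)
    intermediate ⇌ isomer of the product (K = 2.10, k = 0.990 min⁻¹)
    crystals ⇌ by-product, rate k5*(cs5 - [by-product]) while solid is left; crystals form when [by-product] > cs5 (solubility = 4.60 mM, k = 8.30 min⁻¹)

The late ratio behaved as thermodynamic control: the half-life of the isomer of the product for going back through the intermediate was 1.5 min, shorter than 4.0 h. In the flask at 4.00 h the target stood at 23.3 %; multiplied by ρ, that gave 52.4 % against 51.0 % of the isomer of the product. The neighbour with 0.480 equiv of coupling partner kept 0.430 % of that partner at 4.00 h. Its target stood at 11.3 %, and ρ gave 25.4 % of the isomer of the product. Its isomer of the product stood at 24.7 %.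

Readings and results stem from a simulated flask on assumed constants; noise was put on by code.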